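**Retrosynthetic overview**
- Target 12 comes from hydroxy-enone 11 by a hydroxyl-directed 1,2-reduction. 11 comes from 9 by desilylation and a 1,2-benzoyl shift from the tertiary to the primary oxygen.
- The trans acetate/benzoate pair of 9 comes from benzoate opening of an acetoxonium ion (C–O), generated from the epoxide of dienone 4 by acetolysis and triflate displacement.
- Dienone 4 comes from an enantioselective benzoyloxylative dearomatisation of phenol 3 (key C–O bond, sets the quaternary carbinol). 3 is silyl-protected salicyl alcohol 1.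
- Rings: the only carbocycle is the benzene ring of 1, carried through. A transient oxirane (5) and then a 1,3-dioxolan-2-ylium ring (8) are formed and opened, in that order.

Assumption: the (R,R)-antipode of the iodoarene catalyst is taken to give (S)-dienone 4; if a test run shows the opposite sense, the (S,S)-catalyst is used.

**Step 1**
Reactants: 1 salicyl alcohol (2-hydroxybenzyl alcohol)
Product: 3 tert-butyl[(2-hydroxybenzyl)oxy]diphenylsilane, via bis-silyl ether 2 (not isolated)
Conditions: TBDPSCl (2.3 equiv), imidazole, DMF, 25 °C; then MeOH, KHF2, 25 °C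
Reagents that add atoms: tert-butyl(chloro)diphenylsilane (TBDPSCl), CC(C)(C)[Si](Cl)(c1ccccc1)c1ccccc1
Why: Exhaustive imidazole-mediated silyl ether formation followed by chemoselective bifluoride cleavage of the much more labile aryl silyl ether leaves only the benzylic oxygen protected; no stereocentre is formed.

**Step 2**
Reactants: 3 tert-butyl[(2-hydroxybenzyl)oxy]diphenylsilane
Product: 4 (1S)-1-{[(tert-butyldiphenylsilyl)oxy]methyl}-2-oxocyclohexa-3,5-dien-1-yl benzoate
Conditions: 2-iodo-1,3-bis{[(2R)-1-oxo-1-(2,4,6-trimethylanilino)propan-2-yl]oxy}benzene (15 mol %), PhCO3H (pre-formed from Bz2O and urea·H2O2), PhCO2H (2 equiv), CHCl3, −20 °C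
Reagents that add atoms: benzoic acid, O=C(O)c1ccccc1
Why: Proposed new method: peroxybenzoic acid oxidises the iodoarene to a chiral trivalent-iodine dibenzoate, the phenol exchanges onto iodine, and a benzoate held by the amide N–H bonds of the C2-symmetric ligand attacks the alkyl-bearing ortho carbon in an associative ligand-coupling step that expels the iodoarene and sets the quaternary C–O stereocentre on one enantiotopic face (the substituted ortho carbon is preferred as in Wessely oxidation, and para attack needs a free phenoxenium ion that the non-ionising solvent disfavours); the closest known reactions are the racemic Wessely acyloxylation of o-alkylphenols and the intramolecular enantioselective Kita-type spirolactonisation with this class of iodoarene catalysts.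

**Step 3**
Reactants: 4 (1S)-1-{[(tert-butyldiphenylsilyl)oxy]methyl}-2-oxocyclohexa-3,5-dien-1-yl benzoate
Product: 6 (1R,2R,3S)-3-(acetyloxy)-1-{[(tert-butyldiphenylsilyl)oxy]methyl}-2-hydroxy-6-oxocyclohex-4-en-1-yl benzoate, via epoxy-enone 5 (not isolated)
Conditions: mCPBA, NaHCO3, CH2Cl2, 0 → 25 °C; aqueous NaHCO3 wash; then AcOH, BF3·OEt2 (10 mol %), CH2Cl2, −20 → 0 °C
Reagents that add atoms: 3-chloroperoxybenzoic acid (mCPBA), OOC(=O)c1cccc(Cl)c1; acetic acid, CC(=O)O
Why: Prilezhaev epoxidation takes the electron-richer γ,δ-alkene on the face anti to the bulky silyloxymethyl group (syn to the benzoate), and Lewis-acid-promoted SN2-type acetolysis at the allylic γ-carbon with inversion gives the trans hydroxy acetate, the cis-disposed tertiary benzoate being unable to participate.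

**Step 4**
Reactants: 6 (1R,2R,3S)-3-(acetyloxy)-1-{[(tert-butyldiphenylsilyl)oxy]methyl}-2-hydroxy-6-oxocyclohex-4-en-1-yl benzoate
Product: 9 (1R,2S,3R)-2-(acetyloxy)-1-{[(tert-butyldiphenylsilyl)oxy]methyl}-6-oxocyclohex-4-ene-1,3-diyl dibenzoate, via triflate 7 (not isolated), via acetoxonium triflate 8 (not isolated)
Conditions: Tf2O, 2,6-di-tert-butyl-4-methylpyridine, CH2Cl2, −40 °C; then Bu4N(O2CPh), −40 → 25 °C
Reagents that add atoms: tetrabutylammonium benzoate, CCCC[N+](CCCC)(CCCC)CCCC.[O-]C(=O)c1ccccc1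
Why: Triflation triggers anti displacement by the neighbouring trans acetate (anchimeric assistance) to a cis-fused acetoxonium ion on the face of the silyloxymethyl group, which benzoate opens by SN2 attack at the less hindered allylic carbon, so the carbinol carbon is inverted once and the allylic carbon once and the acetate ends trans to the tertiary oxygen (Prévost/Winstein acyloxonium chemistry).

**Step 5**
Reactants: 9 (1R,2S,3R)-2-(acetyloxy)-1-{[(tert-butyldiphenylsilyl)oxy]methyl}-6-oxocyclohex-4-ene-1,3-diyl dibenzoate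
Product: 11 [(1R,5R,6S)-6-(acetyloxy)-5-(benzoyloxy)-1-hydroxy-2-oxocyclohex-3-en-1-yl]methyl benzoate, via primary alcohol 10 (not isolated)
Conditions: HF·pyridine, pyridine, THF, 0 → 25 °C; then imidazole (0.2 equiv), CH2Cl2, 25 °C
Reagents that add atoms: none
Why: Fluoride desilylation frees the primary alcohol, to which the activated tertiary α-keto benzoate transfers through a five-membered ortho-acid intermediate (base-catalysed 1,2 O-to-O acyl migration), giving the only acyl isomer in which just the tertiary hydroxyl is free; no stereocentre changes.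

**Step 6**
Reactants: 11 [(1R,5R,6S)-6-(acetyloxy)-5-(benzoyloxy)-1-hydroxy-2-oxocyclohex-3-en-1-yl]methyl benzoate
Product: 12 [(1S,2R,5R,6S)-6-(acetyloxy)-5-(benzoyloxy)-1,2-dihydroxycyclohex-3-en-1-yl]methyl benzoate
Conditions: Me4NBH(OAc)3, MeCN/AcOH (1:1), −30 °C
Reagents that add atoms: none
Why: Hydroxyl-directed (Evans–Saksena type) reduction: the tertiary alcohol binds the acetoxyborohydride and delivers hydride to the carbonyl face it occupies, giving the 1,2-reduced allylic alcohol trans to the tertiary hydroxyl while the esters are untouched.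

**Compound list**
1 | salicyl alcohol (2-hydroxybenzyl alcohol) | OCc1ccccc1O | starting material
2 | tert-butyl{2-[(tert-butyldiphenylsilyloxy)methyl]phenoxy}diphenylsilane (bis-silyl ether) | CC(C)(C)[Si](c1ccccc1)(c1ccccc1)OCc1ccccc1O[Si](c1ccccc1)(c1ccccc1)C(C)(C)C | intermediate (not isolated)
3 | tert-butyl[(2-hydroxybenzyl)oxy]diphenylsilane | CC(C)(C)[Si](c1ccccc1)(c1ccccc1)OCc1ccccc1O | intermediate
4 | (1S)-1-{[(tert-butyldiphenylsilyl)oxy]methyl}-2-oxocyclohexa-3,5-dien-1-yl benzoate | C1=CC=CC(=O)[C@@]1(OC(=O)c2ccccc2)CO[Si](c2ccccc2)(c2ccccc2)C(C)(C)C | intermediate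
5 | (1R,2R,6R)-2-{[(tert-butyldiphenylsilyl)oxy]methyl}-3-oxo-7-oxabicyclo[4.1.0]hept-4-en-2-yl benzoate (epoxide cis to the benzoate) | O1[C@@H]2[C@H]1C=CC(=O)[C@@]2(OC(=O)c3ccccc3)CO[Si](c3ccccc3)(c3ccccc3)C(C)(C)C | intermediate (not isolated)
6 | (1R,2R,3S)-3-(acetyloxy)-1-{[(tert-butyldiphenylsilyl)oxy]methyl}-2-hydroxy-6-oxocyclohex-4-en-1-yl benzoate | O[C@@H]1[C@@H](OC(C)=O)C=CC(=O)[C@@]1(OC(=O)c2ccccc2)CO[Si](c2ccccc2)(c2ccccc2)C(C)(C)C | intermediate
7 | (1R,2R,3S)-3-(acetyloxy)-1-{[(tert-butyldiphenylsilyl)oxy]methyl}-6-oxo-2-{[(trifluoromethyl)sulfonyl]oxy}cyclohex-4-en-1-yl benzoate | FC(F)(F)S(=O)(=O)O[C@@H]1[C@@H](OC(C)=O)C=CC(=O)[C@@]1(OC(=O)c2ccccc2)CO[Si](c2ccccc2)(c2ccccc2)C(C)(C)C | intermediate (not isolated)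
8 | (3aS,4R,7aS)-4-(benzoyloxy)-4-{[(tert-butyldiphenylsilyl)oxy]methyl}-2-methyl-5-oxo-3a,4,5,7a-tetrahydro-1,3-benzodioxol-2-ylium trifluoromethanesulfonate (cis-fused acetoxonium ion) | CC1=[O+][C@H]2[C@@H](O1)C=CC(=O)[C@@]2(OC(=O)c3ccccc3)CO[Si](c3ccccc3)(c3ccccc3)C(C)(C)C.[O-]S(=O)(=O)C(F)(F)F | intermediate (not isolated)
9 | (1R,2S,3R)-2-(acetyloxy)-1-{[(tert-butyldiphenylsilyl)oxy]methyl}-6-oxocyclohex-4-ene-1,3-diyl dibenzoate | CC(=O)O[C@H]1[C@H](OC(=O)c2ccccc2)C=CC(=O)[C@@]1(OC(=O)c2ccccc2)CO[Si](c2ccccc2)(c2ccccc2)C(C)(C)C | intermediate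
10 | (1R,2S,3R)-2-(acetyloxy)-1-(hydroxymethyl)-6-oxocyclohex-4-ene-1,3-diyl dibenzoate | CC(=O)O[C@H]1[C@H](OC(=O)c2ccccc2)C=CC(=O)[C@@]1(OC(=O)c2ccccc2)CO | intermediate (not isolated)
11 | [(1R,5R,6S)-6-(acetyloxy)-5-(benzoyloxy)-1-hydroxy-2-oxocyclohex-3-en-1-yl]methyl benzoate | CC(=O)O[C@H]1[C@H](OC(=O)c2ccccc2)C=CC(=O)[C@@]1(O)COC(=O)c1ccccc1 | intermediate
12 | [(1S,2R,5R,6S)-6-(acetyloxy)-5-(benzoyloxy)-1,2-dihydroxycyclohex-3-en-1-yl]methyl benzoate | CC(=O)O[C@H]1[C@H](OC(=O)c2ccccc2)C=C[C@@H](O)[C@@]1(O)COC(=O)c1ccccc1 | target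

**Step count and risks**
Total steps: 6. Longest linear sequence: 6 steps (1 → 12).

Step 2 (the proposed new method) is the most likely to fail. Oxidation may occur at the para or the unsubstituted ortho position, the enantioselectivity of an intermolecular carboxylate transfer is unproven, and 4 can slowly dimerise. The fallback sets out from 3 and returns at 4. Classical Wessely oxidation with Pb(OAc)4 and excess benzoic acid in CH2Cl2 at 0 °C (tetravalent lead benzoate formed in the flask) gives racemic 1-{[(tert-butyldiphenylsilyl)oxy]methyl}-2-oxocyclohexa-3,5-dien-1-yl benzoate F1. Preparative chiral-phase SFC then delivers 4 and the unwanted (1R)-1-{[(tert-butyldiphenylsilyl)oxy]methyl}-2-oxocyclohexa-3,5-dien-1-yl benzoate F2, which is discarded.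

Step 4 is the second risk. Triflation of the hindered alcohol may be slow, the tertiary benzoate of 6 can shift to the neighbouring cis hydroxyl before triflation, and water capture of the acetoxonium ion would give a cis hydroxy ester. The fallback sets out from 4 (bypassing 6) and returns at 9 by a halonium-based Prévost sequence. N-Iodosuccinimide in AcOH/NaOAc at 25 °C forms the iodonium ion anti to the silyloxymethyl group, and acetate opens it at the allylic carbon to give (1S,2R,3S)-3-(acetyloxy)-1-{[(tert-butyldiphenylsilyl)oxy]methyl}-2-iodo-6-oxocyclohex-4-en-1-yl benzoate F3. AgO2CPh (silver benzoate) in dry toluene at 60 °C then removes iodide with acetate participation, giving the same acetoxonium cation as in 8, which benzoate opens to 9. This is kept as the fallback because an iodonium ion on the other face could be trapped by the tertiary benzoate.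

Step 5 is the third risk. The unmasked β-hydroxy ketone 10 can undergo retro-aldol loss of formaldehyde, and the cis acetate can compete for the primary hydroxyl by 1,3-migration. The fallback sets out from 9 and returns at 12, removing the ketone first. Luche reduction (NaBH4, CeCl3·7H2O, MeOH, −78 °C), with hydride entering anti to the silyloxymethyl group, gives (1S,2S,3R,6R)-2-(acetyloxy)-1-{[(tert-butyldiphenylsilyl)oxy]methyl}-6-hydroxycyclohex-4-ene-1,3-diyl dibenzoate F4. HF·pyridine in THF/pyridine then gives (1S,2S,3R,6R)-2-(acetyloxy)-6-hydroxy-1-(hydroxymethyl)cyclohex-4-ene-1,3-diyl dibenzoate F5, which is not isolated. Its tertiary benzoate shifts to the primary oxygen (imidazole, CH2Cl2) faster than to the trans ring hydroxyl, giving 12 directly.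

**Further compounds**
F1 | step 2 | racemic 1-{[(tert-butyldiphenylsilyl)oxy]methyl}-2-oxocyclohexa-3,5-dien-1-yl benzoate | C1=CC=CC(=O)C1(OC(=O)c2ccccc2)CO[Si](c2ccccc2)(c2ccccc2)C(C)(C)C
F2 | step 2 | (1R)-1-{[(tert-butyldiphenylsilyl)oxy]methyl}-2-oxocyclohexa-3,5-dien-1-yl benzoate | C1=CC=CC(=O)[C@]1(OC(=O)c2ccccc2)CO[Si](c2ccccc2)(c2ccccc2)C(C)(C)C
F3 | step 4 | (1S,2R,3S)-3-(acetyloxy)-1-{[(tert-butyldiphenylsilyl)oxy]methyl}-2-iodo-6-oxocyclohex-4-en-1-yl benzoate | I[C@@H]1[C@@H](OC(C)=O)C=CC(=O)[C@@]1(OC(=O)c2ccccc2)CO[Si](c2ccccc2)(c2ccccc2)C(C)(C)C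
F4 | step 5 | (1S,2S,3R,6R)-2-(acetyloxy)-1-{[(tert-butyldiphenylsilyl)oxy]methyl}-6-hydroxycyclohex-4-ene-1,3-diyl dibenzoate | CC(=O)O[C@H]1[C@H](OC(=O)c2ccccc2)C=C[C@@H](O)[C@@]1(OC(=O)c2ccccc2)CO[Si](c2ccccc2)(c2ccccc2)C(C)(C)C
F5 | step 5 | (1S,2S,3R,6R)-2-(acetyloxy)-6-hydroxy-1-(hydroxymethyl)cyclohex-4-ene-1,3-diyl dibenzoate | CC(=O)O[C@H]1[C@H](OC(=O)c2ccccc2)C=C[C@@H](O)[C@@]1(OC(=O)c2ccccc2)CO
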